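This flask grows slower as it runs, so one time constant will not describe it.

all flasks: partner 0.106 M
- east: starting material 0.071 M; the very flask that is asked about, followed so far
- north: starting material 0.048 M; run made earlier
- flask: starting material 0.071 M; time 12 h

| run | time / h | starting material / % | bis adduct / % |
|---|---|---|---|
| east | 0.417 | 82 | 5 |
| east | 0.833 | 70 | 7 |
| east | 2.00 | 47 | 8 |
| east | 5.00 | 24 | 3 |
| north | 3.00 | 34 | 5 |
| north | 6.00 | 15 | 3 |
| north | 10.0 | 8 | 0 |
| north | 12.0 | 8 | 2 |

(readings scatter by 2 percentage points)

1. amount of starting material in percent of the starting material charged, at 40 min, 3.0 h and 12 h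



Let f be the fraction of starting material left. The east run is this same flask, and up to 0.417 h it gives an early time constant τ_e of 2.10 h. This is our full-partner time, a pseudo-first-order time constant with partner near its charge. From 2.00 h to 5.00 h the late time constant τ_l is 4.46 h, longer than τ_e. The north run slows as well, reading 8% at 10.0 h and 8% at 12.0 h.

We take the decay rate to follow partner, so the ratio τ_e/τ_l reads partner's share in that stretch as 47.1%. Starting material then stood near 33.6%. We join the two ends by letting partner's share follow f, which gives f = 1/(1 + t/τ_e). Our line gives 75.9%, 41.2% and 14.9%. It runs high, with 29.6% at 5.00 h against a reading of 24%, because the share of partner we read for that stretch stood above f there.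

The forecast says 75%, 36% and 10%, lower than our line at each point. For its last value it argues: "This hints at a reversible step".

The flask gives 74.2%, 37.9% and 13.2%, by these steps:

    starting material + partner → mono adduct (k = 4.70 M⁻¹ h⁻¹)
    partner + mono adduct → bis adduct (k = 4.60 M⁻¹ h⁻¹)
    partner + bis adduct → triple product (k = 12.0 M⁻¹ h⁻¹)
    mono adduct → decomposed reagent (k = 0.690 h⁻¹)

At 12.0 h partner stands at 14.8% of its charge, beside 13.2% of the starting material. Dividing τ_e by that share puts the time constant of the east flask at 14.2 h by then. At twice the dilution τ_e doubles, so our line gives 25.9% for 12 h, and that flask holds 21.2%.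

(All runs were generated by integration for substances that don't exist; the scatter is artificial.)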